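**Strategy**

The carbon skeleton comes from sclareol; allyl phenyl sulfone supplies C14, C15 and a temporary carbon, C13a. An intramolecular enone–alkene [2+2] photocycloaddition builds the cyclobutane (C8, C9, C14, C15) together with a six-membered carbocycle in which C13a sits between C13 and C14. Everything rests on the Lewis-acid rearrangement of its 13,13a-epoxide: the C13a–C14 ring bond shifts to the tertiary, methyl-bearing C13, so that the cyclohexane contracts to the cyclopentane C9–C11–C12–C13–C14, the quaternary C13 stereocentre is set by inversion, and C13a is pushed out as a formyl group, which a Baeyer–Villiger oxidation later exchanges for the C13 hydroxyl. The step exploits the fully substituted C13 next to ring-fusion carbon C14.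

Key step: step 8

Remark: labdane numbering is used throughout; C13a is the extra carbon between C13 and C14 that is present until step 8; "H-14 face" means the face of the new ring anti to the cyclobutane; 1 and 6 are taken as commercial.

**Route**

Step 1
Reactants: 1 (−)-sclareol
Product: 4 8α-hydroxy-14,15-dinorlabdan-13-one, via sclareol 14,15-diol 2 (not isolated), via 13-hydroxy-14-aldehyde 3 (not isolated)
Conditions: OsO4 (2 mol %), NaIO4 (4 equiv), 2,6-lutidine, dioxane/H2O, rt
Reagents that add atoms: none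
Why: Lemieux–Johnson cleavage of the vinyl group gives the tertiary α-hydroxy aldehyde, whose hydrate is cleaved once more by periodate to the methyl ketone; this deliberately erases the C13 stereocentre and should leave the hindered 8α-OH untouched.

Step 2
Reactants: 4 8α-hydroxy-14,15-dinorlabdan-13-one
Product: 5 14,15-dinorlabd-8-en-13-one
Conditions: PPh3, I2, CH2Cl2, rt
Reagents that add atoms: none
Why: PPh3/I2 dehydration of a tertiary alcohol (oxyphosphonium, E1-type loss) should give the thermodynamically preferred tetrasubstituted C8=C9 alkene, as known for 8α-hydroxy labdanes and drimanes; no stereocentre is formed.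

Step 3
Reactants: 5 14,15-dinorlabd-8-en-13-one, 6 allyl phenyl sulfone
Product: 8 13-acetoxy-13a-(phenylsulfonyl)-13a-homolabda-8,14-diene (diastereomer mixture at C13 and C13a), via lithium alkoxide 7 (not isolated)
Conditions: 6, n-BuLi, THF, −78 °C; then 5; then Ac2O, −78 to 0 °C
Reagents that add atoms: acetic anhydride, CC(=O)OC(C)=O
Why: First half of a Julia–Lythgoe olefination: the lithiated allyl sulfone adds through its α-carbon to the methyl ketone and the tertiary alkoxide is acetylated before it can revert; C13 and C13a form without control and both are removed in step 6.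

Step 4
Reactants: 8 13-acetoxy-13a-(phenylsulfonyl)-13a-homolabda-8,14-diene
Product: 9 13-acetoxy-13a-(phenylsulfonyl)-13a-homolabda-8,14-dien-7-one
Conditions: CrO3·2C5H5N (excess), CH2Cl2, rt
Reagents that add atoms: chromium trioxide–pyridine complex, O=[Cr](=O)=O.c1ccncc1.c1ccncc1
Why: Allylic oxidation with the CrO3–pyridine complex should convert the ring methylene C7 beside the tetrasubstituted alkene into the conjugated ketone, in preference to the side-chain C11 methylene and the electron-poor allyl sulfone; no stereocentre is formed.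

Step 5
Reactants: 9 13-acetoxy-13a-(phenylsulfonyl)-13a-homolabda-8,14-dien-7-one
Product: 10 13-acetoxy-13a-(phenylsulfonyl)-8α,15:9α,14-dicyclo-13a-homolabdan-7-one
Conditions: hν (350 nm, Pyrex), degassed MeCN, rt
Reagents that add atoms: none
Why: Intramolecular enone–alkene [2+2] photocycloaddition through the enone triplet: the four-atom tether closes the six-membered ring first (C9–C14) and then the cyclobutane (C8–C15), and the alkene adds to the α-face anti to the axial C10 methyl, which sets C8 (CH3 β), C9 (C11 β) and C14 (H on the C10 side, cis-fused rings).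

Step 6
Reactants: 10 13-acetoxy-13a-(phenylsulfonyl)-8α,15:9α,14-dicyclo-13a-homolabdan-7-one
Product: 11 8α,15:9α,14-dicyclo-13a-homolabd-13(13a)-en-7-one
Conditions: Na(Hg) (6 %), Na2HPO4, THF/MeOH, −20 °C
Reagents that add atoms: none
Why: Julia–Lythgoe reductive elimination expels benzenesulfinate and acetate, so all diastereomers of 10 should converge on one alkene whose position (C13=C13a) is fixed by the sulfone and whose geometry is fixed by the ring.

Step 7
Reactants: 11 8α,15:9α,14-dicyclo-13a-homolabd-13(13a)-en-7-one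
Product: 12 (13S,13aR)-13,13a-epoxy-8α,15:9α,14-dicyclo-13a-homolabdan-7-one
Conditions: DMDO, acetone/CH2Cl2, 0 °C
Reagents that add atoms: dimethyldioxirane, CC1(C)OO1
Why: Epoxidation with dimethyldioxirane should take place on the convex face of the bicyclo[4.2.0]octene (the H-14 face, anti to the cyclobutane carbons C8 and C15), which sets C13 and C13a.

Step 8
Reactants: 12 (13S,13aR)-13,13a-epoxy-8α,15:9α,14-dicyclo-13a-homolabdan-7-one
Product: 13 (13S)-13-formyl-8α,15:9α,14-dicyclolabdan-7-one
Conditions: MeAl(OC6H2-4-Br-2,6-tBu2)2 (MABR, 20 mol %), CH2Cl2, −78 to −20 °C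
Reagents that add atoms: none
Why: The bulky aluminium Lewis acid binds the epoxide oxygen and ionises the tertiary C13–O bond, and the C13a–C14 σ-bond of the cyclohexane migrates to C13 on the face opposite to the leaving oxygen while C13a becomes the formyl carbon. The closest known reaction type is the Meinwald (semipinacol) rearrangement of trisubstituted epoxides with ring contraction, as in 1-methylcyclohexene oxide to 1-methylcyclopentanecarbaldehyde. The cyclopentane C9–C11–C12–C13–C14 is closed by a suprafacial 1,2-alkyl shift of C14 from C13a to C13 and not by a cyclisation, so C14 keeps its configuration and the cis fusion to the cyclobutane from step 5 is carried over. The new quaternary stereocentre C13 is controlled by the epoxide: oxygen leaves from the H-14 face, C14 enters from the cyclobutane face, and the formyl group therefore ends on the H-14 face with the methyl on the cyclobutane face. The step needs migration of the ring bond to win over the shift of the C13a hydride (which would give the cyclohexanone) and needs the cyclobutane to survive; the bulky, aprotic MABR is expected to favour alkyl over hydride migration in such epoxides, and the cation is formed at C13, which is not bonded to the four-membered ring.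

Step 9
Reactants: 13 (13S)-13-formyl-8α,15:9α,14-dicyclolabdan-7-one
Product: 15 (13S)-13-hydroxy-8α,15:9α,14-dicyclolabdan-7-one, via 13-formate 14 (not isolated)
Conditions: mCPBA, CH2Cl2, 0 °C; then K2CO3 (cat.), MeOH, rt
Reagents that add atoms: 3-chloroperbenzoic acid, OOC(=O)c1cccc(Cl)c1
Why: Baeyer–Villiger oxidation of the α-quaternary aldehyde (the tertiary C13 migrates in preference to hydride and with retention) gives the formate, which is removed by methanolysis; the hindered C7 ketone beside the quaternary C8 should not react at 0 °C.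

Step 10
Reactants: 15 (13S)-13-hydroxy-8α,15:9α,14-dicyclolabdan-7-one
Product: 16 (13S)-13-(trimethylsilyloxy)-8α,15:9α,14-dicyclolabdan-7-one
Conditions: N-(trimethylsilyl)imidazole, CH2Cl2, rt
Reagents that add atoms: N-(trimethylsilyl)imidazole, C[Si](C)(C)n1ccnc1
Why: Silylation of the tertiary alcohol with a strong silyl donor masks the hydroxyl so that the enolate of step 11 is acetylated on the enolate oxygen only.

Step 11
Reactants: 16 (13S)-13-(trimethylsilyloxy)-8α,15:9α,14-dicyclolabdan-7-one
Product: 18 7-acetoxy-13-(trimethylsilyloxy)-8α,15:9α,14-dicyclolabd-6-ene, via lithium enolate 17 (not isolated)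
Conditions: LiN(SiMe3)2, THF, −78 °C; then Ac2O
Reagents that add atoms: acetic anhydride, CC(=O)OC(C)=O
Why: The C7 ketone can enolise only toward C6 (C8 is quaternary), and O-acetylation of the lithium enolate gives the enol acetate.

Step 12
Reactants: 18 7-acetoxy-13-(trimethylsilyloxy)-8α,15:9α,14-dicyclolabd-6-ene
Product: 21 6β-acetoxy-13-hydroxy-8α,15:9α,14-dicyclolabdan-7-one (13S; target CNP0330581.1), via epoxy acetate 19 (not isolated), via silyl ether 20 (not isolated)
Conditions: DMDO, acetone/CH2Cl2, 0 °C; evaporate; PhMe, 110 °C; then AcOH/THF/H2O, rt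
Reagents that add atoms: dimethyldioxirane, CC1(C)OO1
Why: Dimethyldioxirane should epoxidise the enol acetate from the α-face (the β-face of C6–C7 is blocked by the axial methyls C17, C19 and C20), the enol ester epoxide rearranges on heating by an intramolecular 1,2-acyloxy shift with inversion at C6 that places the acetate in the hindered 6β position and turns the epoxide oxygen into the C7 carbonyl, and mild acid then removes the silyl group without touching the epimerisable C6.

**Compound list**

1 | (−)-sclareol, (13R)-labd-14-ene-8α,13-diol | C1C[C@@](C)(O)[C@H](CC[C@@](C)(O)C=C)[C@@]2(C)CCCC(C)(C)[C@H]12 | starting material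
2 | sclareol 14,15-diol, (13R)-labdane-8α,13,14,15-tetrol (C14 unassigned) | C1C[C@@](C)(O)[C@H](CC[C@@](C)(O)C(O)CO)[C@@]2(C)CCCC(C)(C)[C@H]12 | intermediate
3 | (13R)-8α,13-dihydroxy-15-norlabdan-14-al | C1C[C@@](C)(O)[C@H](CC[C@@](C)(O)C=O)[C@@]2(C)CCCC(C)(C)[C@H]12 | intermediate
4 | 8α-hydroxy-14,15-dinorlabdan-13-one | C1C[C@@](C)(O)[C@H](CCC(C)=O)[C@@]2(C)CCCC(C)(C)[C@H]12 | intermediate
5 | 14,15-dinorlabd-8-en-13-one | C1CC(C)=C(CCC(C)=O)[C@@]2(C)CCCC(C)(C)[C@H]12 | intermediate
6 | allyl phenyl sulfone | C=CCS(=O)(=O)c1ccccc1 | starting material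
7 | lithium alkoxide of 13-hydroxy-13a-(phenylsulfonyl)-13a-homolabda-8,14-diene (C13, C13a unassigned) | C1CC(C)=C(CCC(C)(O[Li])C(C=C)S(=O)(=O)c3ccccc3)[C@@]2(C)CCCC(C)(C)[C@H]12 | intermediate
8 | 13-acetoxy-13a-(phenylsulfonyl)-13a-homolabda-8,14-diene (C13, C13a unassigned) | C1CC(C)=C(CCC(C)(OC(C)=O)C(C=C)S(=O)(=O)c3ccccc3)[C@@]2(C)CCCC(C)(C)[C@H]12 | intermediate
9 | 13-acetoxy-13a-(phenylsulfonyl)-13a-homolabda-8,14-dien-7-one (C13, C13a unassigned) | C1C(=O)C(C)=C(CCC(C)(OC(C)=O)C(C=C)S(=O)(=O)c3ccccc3)[C@@]2(C)CCCC(C)(C)[C@H]12 | intermediate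
10 | 13-acetoxy-13a-(phenylsulfonyl)-8α,15:9α,14-dicyclo-13a-homolabdan-7-one (α-face cyclobutane C8–C9–C14–C15 fused to the ring C9–C11–C12–C13–C13a–C14; H-14 on the C10 side; C13, C13a unassigned) | C1C(=O)[C@@]2(C)C[C@H]3[C@@]2(CCC(C)(OC(C)=O)C3S(=O)(=O)c4ccccc4)[C@@]2(C)CCCC(C)(C)[C@H]12 | intermediate
11 | 8α,15:9α,14-dicyclo-13a-homolabd-13(13a)-en-7-one | C1C(=O)[C@@]2(C)C[C@H]3[C@@]2(CCC(C)=C3)[C@@]2(C)CCCC(C)(C)[C@H]12 | intermediate
12 | (13S,13aR)-13,13a-epoxy-8α,15:9α,14-dicyclo-13a-homolabdan-7-one (epoxide oxygen on the H-14 face) | C1C(=O)[C@@]2(C)C[C@H]3[C@@]2(CC[C@]5(C)O[C@H]35)[C@@]2(C)CCCC(C)(C)[C@H]12 | intermediate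
13 | (13S)-13-formyl-8α,15:9α,14-dicyclolabdan-7-one (formyl on the H-14 face, C16 methyl on the cyclobutane face) | C1C(=O)[C@@]2(C)C[C@H]3[C@@]2(CC[C@]3(C)C=O)[C@@]2(C)CCCC(C)(C)[C@H]12 | intermediate
14 | (13S)-13-formyloxy-8α,15:9α,14-dicyclolabdan-7-one | C1C(=O)[C@@]2(C)C[C@H]3[C@@]2(CC[C@]3(C)OC=O)[C@@]2(C)CCCC(C)(C)[C@H]12 | intermediate
15 | (13S)-13-hydroxy-8α,15:9α,14-dicyclolabdan-7-one | C1C(=O)[C@@]2(C)C[C@H]3[C@@]2(CC[C@]3(C)O)[C@@]2(C)CCCC(C)(C)[C@H]12 | intermediate
16 | (13S)-13-(trimethylsilyloxy)-8α,15:9α,14-dicyclolabdan-7-one | C1C(=O)[C@@]2(C)C[C@H]3[C@@]2(CC[C@]3(C)O[Si](C)(C)C)[C@@]2(C)CCCC(C)(C)[C@H]12 | intermediate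
17 | lithium 6-en-7-olate of 16 | C1=C(O[Li])[C@@]2(C)C[C@H]3[C@@]2(CC[C@]3(C)O[Si](C)(C)C)[C@@]2(C)CCCC(C)(C)[C@H]12 | intermediate
18 | 7-acetoxy-13-(trimethylsilyloxy)-8α,15:9α,14-dicyclolabd-6-ene | C1=C(OC(C)=O)[C@@]2(C)C[C@H]3[C@@]2(CC[C@]3(C)O[Si](C)(C)C)[C@@]2(C)CCCC(C)(C)[C@H]12 | intermediate
19 | 7β-acetoxy-6α,7α-epoxy-13-(trimethylsilyloxy)-8α,15:9α,14-dicyclolabdane | O4[C@H]1[C@]4(OC(C)=O)[C@@]2(C)C[C@H]3[C@@]2(CC[C@]3(C)O[Si](C)(C)C)[C@@]2(C)CCCC(C)(C)[C@H]12 | intermediate
20 | 6β-acetoxy-13-(trimethylsilyloxy)-8α,15:9α,14-dicyclolabdan-7-one | CC(=O)O[C@@H]1C(=O)[C@@]2(C)C[C@H]3[C@@]2(CC[C@]3(C)O[Si](C)(C)C)[C@@]2(C)CCCC(C)(C)[C@H]12 | intermediate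
21 | 6β-acetoxy-13-hydroxy-8α,15:9α,14-dicyclolabdan-7-one, (13S) | CC(=O)O[C@@H]1C(=O)[C@@]2(C)C[C@H]3[C@@]2(CC[C@]3(C)O)[C@@]2(C)CCCC(C)(C)[C@H]12 | target

**Step count and risks**

Total step count: 12. Longest linear sequence: 12 steps (1 to 21).

Most likely to fail, step 8 (key step). After ionisation of the C13–O bond the hydride on C13a lies antiperiplanar to the breaking bond and may shift faster than the ring bond, so that the ring is not contracted. The fallback sets out from 12 and comes back at 13. It uses that hydride shift on purpose (BF3·OEt2, benzene) to make the 13a-ketone F1. Bromination through the enol (PhNMe3Br3, THF) toward the methyl-bearing C13 and from the H-14 face should give the α-bromo ketone F2. A Favorskii ring contraction (NaOMe, MeOH) then gives the methyl ester F3: C14 displaces bromide from the cyclobutane face, so C13 ends with the same configuration as in 13. LiAlH4 reduces the ester and the C7 ketone to the diol F4, and Dess–Martin periodinane oxidises both carbinols to give 13.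

Step 5. Closure of the six-membered ring from the enone triplet may be slow, so that hydrogen abstraction from the sulfonyl-bearing carbon or crossed addition competes. The fallback sets out from 5 and comes back at 11. Oxidation with CrO3·2C5H5N gives the ene-dione F5. Intermolecular [2+2] photocycloaddition with excess 1,3-butadiene (C=CC=C, 350 nm) gives the vinylcyclobutane F6, of which only the isomer with the vinyl group on C14 cis to C11 is carried on after separation. Methylenation of the unhindered C13 ketone (Ph3P=CH2) gives the diene F7, and ring-closing metathesis with the second-generation Grubbs catalyst RuCl2(=CHPh)(H2IMes)(PCy3) closes the cyclohexene of 11.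

Step 12. The enol acetate may be epoxidised from the β-face, or the acyloxy shift may run through an ionic path with retention; both would put the acetate in the 6α position. The fallback sets out from 16 and comes back at 20. TMSOTf/Et3N gives the silyl enol ether F8, and a Rubottom oxidation (mCPBA, then mild acid) gives the 6α-hydroxy ketone F9, the oxygen staying on the open α-face. Tf2O/pyridine gives the 6α-triflate F10, which CsOAc with 18-crown-6 in toluene should displace with inversion (SN2) to give 20; desilylation as in step 12 follows.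

Further compounds
F1 | step 8 | 8α,15:9α,14-dicyclo-13a-homolabdane-7,13a-dione (C13 unassigned) | C1C(=O)[C@@]2(C)C[C@H]3[C@@]2(CCC(C)C3=O)[C@@]2(C)CCCC(C)(C)[C@H]12
F2 | step 8 | 13-bromo-8α,15:9α,14-dicyclo-13a-homolabdane-7,13a-dione (bromine on the H-14 face) | C1C(=O)[C@@]2(C)C[C@H]3[C@@]2(CC[C@](C)(Br)C3=O)[C@@]2(C)CCCC(C)(C)[C@H]12
F3 | step 8 | (13S)-13-(methoxycarbonyl)-8α,15:9α,14-dicyclolabdan-7-one | C1C(=O)[C@@]2(C)C[C@H]3[C@@]2(CC[C@]3(C)C(=O)OC)[C@@]2(C)CCCC(C)(C)[C@H]12
F4 | step 8 | (13S)-13-(hydroxymethyl)-8α,15:9α,14-dicyclolabdan-7-ol (C7 unassigned) | C1C(O)[C@@]2(C)C[C@H]3[C@@]2(CC[C@]3(C)CO)[C@@]2(C)CCCC(C)(C)[C@H]12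
F5 | step 5 | 14,15-dinorlabd-8-ene-7,13-dione | C1C(=O)C(C)=C(CCC(C)=O)[C@@]2(C)CCCC(C)(C)[C@H]12
F6 | step 5 | 14-vinyl-8α,15:9α,14-dicyclo-14,15-dinorlabdane-7,13-dione numbered so that the vinyl-bearing cyclobutane carbon is C14 (vinyl cis to C11) | C1C(=O)[C@@]2(C)C[C@H](C=C)[C@@]2(CCC(C)=O)[C@@]2(C)CCCC(C)(C)[C@H]12
F7 | step 5 | 13-methylene analogue of F6 (isopropenyl side chain, C14 vinyl) | C1C(=O)[C@@]2(C)C[C@H](C=C)[C@@]2(CCC(C)=C)[C@@]2(C)CCCC(C)(C)[C@H]12
F8 | step 12 | 7,13-bis(trimethylsilyloxy)-8α,15:9α,14-dicyclolabd-6-ene | C1=C(O[Si](C)(C)C)[C@@]2(C)C[C@H]3[C@@]2(CC[C@]3(C)O[Si](C)(C)C)[C@@]2(C)CCCC(C)(C)[C@H]12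
F9 | step 12 | 6α-hydroxy-13-(trimethylsilyloxy)-8α,15:9α,14-dicyclolabdan-7-one | O[C@H]1C(=O)[C@@]2(C)C[C@H]3[C@@]2(CC[C@]3(C)O[Si](C)(C)C)[C@@]2(C)CCCC(C)(C)[C@H]12
F10 | step 12 | 6α-(trifluoromethylsulfonyloxy)-13-(trimethylsilyloxy)-8α,15:9α,14-dicyclolabdan-7-one | FC(F)(F)S(=O)(=O)O[C@H]1C(=O)[C@@]2(C)C[C@H]3[C@@]2(CC[C@]3(C)O[Si](C)(C)C)[C@@]2(C)CCCC(C)(C)[C@H]12
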